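A percentage of capped ends is a poor thing to carry from one run to the next: after 3.00 min the beta run read 19.5% and the eta run 12.9%, though both had been charged with 0.010 M of one-sided end groups. So I asked what that percentage was a share of. I took the capped-end ceiling C, the charge of one-sided end groups over the charge of first end groups, which came to 10.0% for your flask. For beta C was 20.0% and for eta 13.3%, so the two readings lay close to it, each being good to 0.5 percentage points. One-sided end groups were the limiting reagent of capping in your flask, with 0.0100 M charged, less than the 0.10 M of first end groups.

| flask | first end groups | second end groups | one-sided end groups | remark | time |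
|---|---|---|---|---|---|
| beta | 0.050 M | 0.11 M | 0.010 M | run made earlier |  |
| eta | 0.075 M | 0.11 M | 0.010 M | run made earlier |  |
| flask | 0.10 M | 0.110 M | 0.0100 M |  | 12 min |

| run | time / min | links / % | capped ends / % | first end groups / % |
|---|---|---|---|---|
| beta | 1.00 | 6.2 | 13.8 | 77.7 |
| beta | 3.00 | 17.0 | 19.5 | 59.6 |
| beta | 6.00 | 28.9 | 19.4 | 46.0 |
| beta | 8.00 | 33.8 | 19.5 | 39.3 |
| beta | 12.0 | 40.0 | 19.1 | 31.7 |
| eta | 1.00 | 7.0 | 10.9 | 78.6 |
| eta | 2.00 | 12.5 | 12.6 | 69.9 |
| eta | 3.00 | 17.7 | 12.9 | 63.1 |
| eta | 6.00 | 28.0 | 13.5 | 48.6 |
| eta | 12.0 | 39.2 | 12.2 | 33.6 |

(each reading ± 0.5 percentage points)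

- amount of links in the flask at 12 min, in percent of the first end groups charged
- amount of capped ends in the flask at 12 min, in percent of the first end groups charged
- concentration of second end groups at 12 min, in M

- in percentages every species weighs as the first end groups in it: one idle adduct or side product counts as two
- for links the idle adduct is counted in
- candidate steps: first end groups + links -> side product; first end groups + one-sided end groups -> capped ends; first end groups + links <-> idle adduct; first end groups + second end groups <-> links
- in an amount of links, one idle adduct counts as one links

I committed to 10.0% of capped ends at 12 min. Going round once more, I put that answer back in, and it left 0.0900 M of first end groups for links, idle adduct and side product. From there I had no quicker route than the forecast, which gave 37.7% of links, 9.9% of capped ends and 0.069 M of second end groups, on the ground that “the one-sided groups are used up within a minute or two”.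

The flask gave 37.9% of links, 10.0% of capped ends and 0.0686 M of second end groups at 12 min.

    first end groups + links → side product (k = 0.00590 L mol⁻¹ s⁻¹)
    first end groups + one-sided end groups → capped ends (k = 0.403 L mol⁻¹ s⁻¹)
    first end groups + links ⇌ idle adduct, settled at all times (K = 9.23 L mol⁻¹)
    first end groups + second end groups ⇌ links (K = 41.5 L mol⁻¹, k = 0.0133 L mol⁻¹ s⁻¹)

Capped ends already stood at 9.20% after 1.20 min, and one-sided end groups were down to 0.00585% of their own charge after 6.00 min. The neighbouring flask with 0.25 M of first end groups and the same one-sided charge has C = 4.00%, and it held 4.00% of capped ends at 12 min.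

(Readings and results were computed for an exercise; the scatter is artificial.)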